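**Strategy.** The tertiary vinyl carbinol C1=C2–C3(Me)–O of the target is treated as the transposed form of a C2,C3-oxirane. The free C4 hydroxyl of (2E,4S)-3,7-dimethylocta-2,6-dien-4-ol, flanked by the geminal C3 methyl, should steer a VO(acac)2-catalysed tert-butyl hydroperoxide epoxidation of the C2=C3 alkene to one face. A single operation thus closes the oxirane (C2, C3, O), forms both C–O bonds and fixes C3 erythro to C4, while the C6=C7 alkene is spared. The precursor is an acyclic secondary allylic alcohol made by asymmetric allylation of tiglic aldehyde and cross-metathesis. Selenide opening at C2, selenoxide elimination towards C1 and two acylations then finish the target.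

Key step: step 3

Remarks on the chemistry:
- Chain numbering used throughout: C1=C2–C3(Me)(OAc)–C4(O-coumaroyl)–C5–C6=C7Me2.
- The target is (3R,4S), with O3 and O4 erythro along C2–C3–C4–C5. The epoxy alcohol that leads to it is (2S,3S) at the ring and (S) at the carbinol.
- Assumption: (E)-4-acetoxycinnamic acid 11 is a purchased compound.

Step 1
Reactants: 1 (E)-2-methylbut-2-enal; 2 allylboronic acid pinacol ester
Product: 4 (2E,4S)-3-methylhepta-2,6-dien-4-ol, via borate ester 3 (not isolated)
Conditions: (S)-TRIP [(S)-3,3'-bis(2,4,6-triisopropylphenyl)-1,1'-binaphthalene-2,2'-diyl hydrogen phosphate] (5 mol%), toluene, −30 °C; then aq. NaHCO3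
Reagents that add atoms: none
Why: Chiral phosphoric acid-catalysed allylboration of an aldehyde through a closed six-membered chair transition state, in which the acid activates the boronate oxygen and orients the formyl group; the (S)-catalyst should direct allyl transfer to the Si face of the enal carbonyl (1,2-addition only) and so set C4 as S, and the B–O bond of 3 is hydrolysed on work-up.

Step 2
Reactants: 4 (2E,4S)-3-methylhepta-2,6-dien-4-ol; 5 2-methylbut-2-ene
Product: 6 (2E,4S)-3,7-dimethylocta-2,6-dien-4-ol
Conditions: second-generation Grubbs catalyst RuCl2(=CHPh)(PCy3)(H2IMes) (3 mol%), 2-methylbut-2-ene (large excess)/CH2Cl2, 23–35 °C, sealed vessel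
Reagents that add atoms: none
Why: Olefin cross-metathesis in which only the monosubstituted terminal alkene engages the ruthenium carbene, because the 1,1,2-trisubstituted C2=C3 alkene is too hindered and ring closure between the two alkenes would need a cyclobutene, while the excess of the volatile partner drives capping to the isopropylidene terminus; the C4 stereocentre is not touched.

Step 3
Reactants: 6 (2E,4S)-3,7-dimethylocta-2,6-dien-4-ol
Product: 7 (1S)-1-[(2S,3S)-2,3-dimethyloxiran-2-yl]-4-methylpent-3-en-1-ol
Conditions: VO(acac)2 (3 mol%), t-BuOOH (1.1 equiv, in decane), CH2Cl2, 0 → 23 °C; aq. Na2S2O3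
Reagents that add atoms: tert-butyl hydroperoxide, CC(C)(C)OO
Why: Tetravalent VO(acac)2 is oxidised by the hydroperoxide to a pentavalent vanadate ester that carries both the C4 alkoxide and the η2-bound tert-butylperoxide, and the peroxide oxygen is then passed intramolecularly to the C2=C3 π bond; this is the hydroxyl-directed vanadium epoxidation of secondary allylic alcohols. The oxirane is closed by a concerted [2+1] oxygen-atom transfer that forms O–C2 and O–C3 on the same face, so the E geometry is carried into the ring and C2 is fixed relative to C3 (C1 and the C3 methyl cis). The face, and with it C3, is set by the C4 stereocentre: with the O–C4–C3=C2 dihedral near 40–50° imposed by the tether, the rotamer that would put C5 beside the geminal C3 methyl suffers allylic 1,2-strain, so H4 takes that place and oxygen should arrive on the face that gives the erythro (2S,3S) epoxide. Site selectivity is needed against the C6=C7 alkene, which is only homoallylic to the directing oxygen and should react much more slowly through a larger, less organised transition state; about one equivalent of oxidant at 0 °C is meant to leave it untouched. The C4 hydroxyl is kept free because it is the directing group.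

Step 4
Reactants: 7 (1S)-1-[(2S,3S)-2,3-dimethyloxiran-2-yl]-4-methylpent-3-en-1-ol
Product: 8 (2R,3S,4S)-3,7-dimethyl-2-(phenylselanyl)oct-6-ene-3,4-diol
Conditions: (PhSe)2 (0.6 equiv), NaBH4 (1.3 equiv), EtOH, 23 °C; then 7, 78 °C
Reagents that add atoms: diphenyl diselenide, c1ccc(cc1)[Se][Se]c1ccccc1
Why: Nucleophilic (SN2) epoxide opening by benzeneselenolate, generated from the diselenide by borohydride reduction, should occur at the less substituted C2 anti to the breaking C2–O bond (inversion at C2, later lost), so the C3–O bond and the C3 and C4 configurations are retained; the weakly basic reagent does not promote Payne migration, which would in any case need attack at the fully substituted C3.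

Step 5
Reactants: 8 (2R,3S,4S)-3,7-dimethyl-2-(phenylselanyl)oct-6-ene-3,4-diol
Product: 10 (3R,4S)-3,7-dimethylocta-1,6-diene-3,4-diol, via selenoxide 9 (not isolated)
Conditions: mCPBA (1.05 equiv), CH2Cl2, −78 °C; then Et3N (4 equiv), −78 → 23 °C
Reagents that add atoms: none
Why: Chemoselective oxidation at selenium followed by thermal syn (Ei) selenoxide elimination; C3 carries no hydrogen, so only a C1 hydrogen can be removed and the C1=C2 vinyl group forms with C3 and C4 unchanged, while the low oxidation temperature and the amine (which buffers the acids and intercepts PhSeOH) protect the C6=C7 alkene.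

Step 6
Reactants: 10 (3R,4S)-3,7-dimethylocta-1,6-diene-3,4-diol; 11 (E)-3-(4-acetoxyphenyl)prop-2-enoic acid
Product: 12 (3R,4S)-3-hydroxy-3,7-dimethylocta-1,6-dien-4-yl (E)-3-(4-acetoxyphenyl)prop-2-enoate
Conditions: EDC·HCl (1.3 equiv), DMAP (0.2 equiv), CH2Cl2, 0 → 23 °C
Reagents that add atoms: none
Why: Carbodiimide/DMAP (Steglich) esterification, in which the secondary C4 hydroxyl is acylated while the tertiary C3 hydroxyl is too hindered to compete; the C4–O bond is not broken, so configuration is retained, and the aryl acetate and the E alkene of the acid are inert to the coupling.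

Step 7
Reactants: 12 (3R,4S)-3-hydroxy-3,7-dimethylocta-1,6-dien-4-yl (E)-3-(4-acetoxyphenyl)prop-2-enoate
Product: 13 (3R,4S)-3-acetoxy-3,7-dimethylocta-1,6-dien-4-yl (E)-3-(4-acetoxyphenyl)prop-2-enoate
Conditions: Ac2O (5 equiv), Et3N (6 equiv), DMAP (0.5 equiv), CH2Cl2, 23–35 °C
Reagents that add atoms: acetic anhydride, CC(=O)OC(C)=O
Why: DMAP-catalysed acetylation of a tertiary alcohol through the N-acetylpyridinium ion, a reaction known for tertiary allylic carbinols of the linalool type; the C3–O bond stays intact so C3 keeps its configuration, and the excess anhydride is meant to outrun any shift of the C4 acyl group, which in any case prefers the secondary oxygen.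

Step 8
Reactants: 13 (3R,4S)-3-acetoxy-3,7-dimethylocta-1,6-dien-4-yl (E)-3-(4-acetoxyphenyl)prop-2-enoate
Product: 14 (3R,4S)-3-acetoxy-3,7-dimethylocta-1,6-dien-4-yl (E)-3-(4-hydroxyphenyl)prop-2-enoate
Conditions: NH4OAc (10 equiv), MeOH/H2O (4:1), 23 °C
Reagents that add atoms: none
Why: Chemoselective solvolysis of a phenolic acetate under near-neutral ammonium acetate catalysis, in which the aryloxide is a far better leaving group than either alkoxide, so the tertiary C3 acetate and the conjugated C4 ester should survive; no stereocentre is involved.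

**Compound list**

1 | (E)-2-methylbut-2-enal (tiglic aldehyde) | C/C=C(\C)C=O | starting material
2 | allylboronic acid pinacol ester (2-allyl-4,4,5,5-tetramethyl-1,3,2-dioxaborolane) | C=CCB1OC(C)(C)C(C)(C)O1 | starting material
3 | 4,4,5,5-tetramethyl-2-{[(2E,4S)-3-methylhepta-2,6-dien-4-yl]oxy}-1,3,2-dioxaborolane (borate ester) | C/C=C(\C)[C@H](CC=C)OB1OC(C)(C)C(C)(C)O1 | intermediate
4 | (2E,4S)-3-methylhepta-2,6-dien-4-ol | C/C=C(\C)[C@H](CC=C)O | intermediate
5 | 2-methylbut-2-ene | CC=C(C)C | starting material
6 | (2E,4S)-3,7-dimethylocta-2,6-dien-4-ol | C/C=C(\C)[C@H](CC=C(C)C)O | intermediate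
7 | (1S)-1-[(2S,3S)-2,3-dimethyloxiran-2-yl]-4-methylpent-3-en-1-ol | C[C@@H]1O[C@@]1(C)[C@H](CC=C(C)C)O | intermediate
8 | (2R,3S,4S)-3,7-dimethyl-2-(phenylselanyl)oct-6-ene-3,4-diol | C[C@@H]([Se]c1ccccc1)[C@@](C)(O)[C@H](CC=C(C)C)O | intermediate
9 | (2R,3S,4S)-3,7-dimethyl-2-(phenylseleninyl)oct-6-ene-3,4-diol (selenoxide, mixture at selenium) | C[C@@H]([Se](=O)c1ccccc1)[C@@](C)(O)[C@H](CC=C(C)C)O | intermediate
10 | (3R,4S)-3,7-dimethylocta-1,6-diene-3,4-diol | C=C[C@@](C)(O)[C@H](CC=C(C)C)O | intermediate
11 | (E)-3-(4-acetoxyphenyl)prop-2-enoic acid (4-acetoxycinnamic acid) | CC(=O)Oc1ccc(/C=C/C(=O)O)cc1 | starting material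
12 | (3R,4S)-3-hydroxy-3,7-dimethylocta-1,6-dien-4-yl (E)-3-(4-acetoxyphenyl)prop-2-enoate | C=C[C@@](C)(O)[C@H](CC=C(C)C)OC(=O)/C=C/c1ccc(OC(C)=O)cc1 | intermediate
13 | (3R,4S)-3-acetoxy-3,7-dimethylocta-1,6-dien-4-yl (E)-3-(4-acetoxyphenyl)prop-2-enoate | C=C[C@@](C)(OC(C)=O)[C@H](CC=C(C)C)OC(=O)/C=C/c1ccc(OC(C)=O)cc1 | intermediate
14 | (3R,4S)-3-acetoxy-3,7-dimethylocta-1,6-dien-4-yl (E)-3-(4-hydroxyphenyl)prop-2-enoate | C=C[C@@](C)(OC(C)=O)[C@H](CC=C(C)C)OC(=O)/C=C/c1ccc(O)cc1 | target

**Totals.** Total step count: 8. Longest linear sequence: 8 steps (1 → 14).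

**Steps most likely to fail, with fallbacks**

Step 3. The risk is loss of site selectivity (oxygen also delivered to the homoallylic C6=C7 alkene) or erosion of the erythro preference. The fallback replaces substrate control by reagent control. Starting from 6, a Katsuki–Sharpless epoxidation is run in the matched pairing: Ti(OiPr)4 (10 mol%), L-(+)-diisopropyl tartrate (12 mol%), t-BuOOH, 4 Å molecular sieves, CH2Cl2, −20 °C. For a secondary allylic alcohol whose carbinol is S with the priority order O > alkenyl > alkyl > H, the L-(+)-tartrate complex is the fast-reacting pair and should give the erythro epoxy alcohol. The C6=C7 alkene has no allylic hydroxyl and is a poor substrate for this catalyst, and any (R)-6 left from step 1 reacts slowly and is removed. The fallback comes back to the route at 7 and makes no new compound F0.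

Step 7. The risk is slow acylation of the hindered tertiary carbinol, which leaves time for a base-induced shift of the C4 acyl group to O3 and acetylation of the freed O4, or for ionisation of the tertiary allylic ester. The fallback reverses the order of the two acylations, so that the acetate is installed while O4 carries no acyl group. Starting from 10, the secondary hydroxyl is silylated selectively (Et3SiCl, imidazole, CH2Cl2, 0 °C) to give (3R,4S)-3,7-dimethyl-4-(triethylsilyloxy)octa-1,6-dien-3-ol F1. The tertiary hydroxyl is then acetylated (Ac2O, Et3N, DMAP, CH2Cl2) to give (3R,4S)-3,7-dimethyl-4-(triethylsilyloxy)octa-1,6-dien-3-yl acetate F2. The silyl ether is cleaved under buffered acidic conditions (HF·pyridine, pyridine, THF, 0 °C), which disfavour acetyl migration, to give (3R,4S)-4-hydroxy-3,7-dimethylocta-1,6-dien-3-yl acetate F3. This is esterified at once with 11 (EDC·HCl, DMAP, CH2Cl2, 0 °C) and so comes back to the route at 13.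

Step 5. The risk is attack of electrophilic selenium by-products or residual peracid on the electron-rich C6=C7 alkene, and slow elimination of the hydrogen-bonded β-hydroxy selenoxide. The fallback carries out the transposition on sulfur, where the elimination is purely thermal and takes place with no oxidant or electrophilic chalcogen species present. Starting from 7, thiophenol and Et3N in MeOH at 60 °C should open the oxirane at C2 to give (2R,3S,4S)-3,7-dimethyl-2-(phenylsulfanyl)oct-6-ene-3,4-diol F4. One equivalent of mCPBA at −78 °C should give (2R,3S,4S)-3,7-dimethyl-2-(phenylsulfinyl)oct-6-ene-3,4-diol F5. Thermolysis in toluene at 110 °C, with CaCO3 and P(OMe)3 as sulfenic acid trap, should effect syn elimination towards C1 (the only β-hydrogens) and comes back to the route at 10.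

Further compounds
F0 | step 3 | none | none
F1 | step 7 | (3R,4S)-3,7-dimethyl-4-(triethylsilyloxy)octa-1,6-dien-3-ol | C=C[C@@](C)(O)[C@H](CC=C(C)C)O[Si](CC)(CC)CC
F2 | step 7 | (3R,4S)-3,7-dimethyl-4-(triethylsilyloxy)octa-1,6-dien-3-yl acetate | C=C[C@@](C)(OC(C)=O)[C@H](CC=C(C)C)O[Si](CC)(CC)CC
F3 | step 7 | (3R,4S)-4-hydroxy-3,7-dimethylocta-1,6-dien-3-yl acetate | C=C[C@@](C)(OC(C)=O)[C@H](CC=C(C)C)O
F4 | step 5 | (2R,3S,4S)-3,7-dimethyl-2-(phenylsulfanyl)oct-6-ene-3,4-diol | C[C@@H](Sc1ccccc1)[C@@](C)(O)[C@H](CC=C(C)C)O
F5 | step 5 | (2R,3S,4S)-3,7-dimethyl-2-(phenylsulfinyl)oct-6-ene-3,4-diol (mixture at sulfur) | C[C@@H](S(=O)c1ccccc1)[C@@](C)(O)[C@H](CC=C(C)C)O
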